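## Retrosynthetic overview

1. Isospiculoic acid A (20) comes from bis-silyl ether 17 by one-pot desilylation and oxidation (carbinol to ketone, CH2OSi to CO2H).
2. 17 comes from the acyclic all-E tetraene 16 by an anodically triggered radical-cation intramolecular [4+2]. The C3a–C7a bond (cyclopentane) forms first, then the C4–C5 bond between the two quaternary carbons (cyclohexene), both in the same step.
3. 16 comes from aldehyde 12 (Wittig, reduction, silylation build the dienophile), and 12 from enal 7 (Wittig and Horner–Wadsworth–Emmons build the phenyltriene).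
4. 7 comes from a chelation-controlled vinylogous Mukaiyama aldol of aldehyde 3 with silyl dienol ether 5 (from 2-ethylhex-2-enal).
5. 3 comes from (R)-Roche ester 1; its single stereocentre (the later C3 methyl centre) relays to all the others.

Assumption: ylides 8 and 13 are bought (each is otherwise one step from the 2-bromo carbonyl compound and PPh3), and minor diastereomers from step 4 are removed by chromatography.

## Route

Step 1
Reactants: 1 methyl (R)-3-hydroxy-2-methylpropanoate
Product: 2 methyl (R)-2-methyl-3-(triethylsilyloxy)propanoate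
Conditions: TESCl, imidazole, CH2Cl2, 0 °C to rt
Reagents that add atoms: chlorotriethylsilane, CC[Si](Cl)(CC)CC
Why: Standard silylation of a primary alcohol; the bought stereocentre is not touched.

Step 2
Reactants: 2 methyl (R)-2-methyl-3-(triethylsilyloxy)propanoate
Product: 3 (R)-2-methyl-3-(triethylsilyloxy)propanal
Conditions: iBu2AlH (1.1 equiv), CH2Cl2, −78 °C; MeOH, aq. KNaC4H4O6 (potassium sodium tartrate)
Reagents that add atoms: none
Why: Low-temperature DIBAL half-reduction stops at the aluminium hemiacetal, and the α-stereocentre is configurationally stable at −78 °C.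

Step 3
Reactants: 4 (E)-2-ethylhex-2-enal
Product: 5 tert-butyl{[(1E,3E)-2-ethylhexa-1,3-dien-1-yl]oxy}dimethylsilane
Conditions: TBSOTf, Et3N, Et2O, 0 °C to rt
Reagents that add atoms: tert-butyldimethylsilyl trifluoromethanesulfonate, CC(C)(C)[Si](C)(C)OS(=O)(=O)C(F)(F)F
Why: Soft γ-enolisation and O-silylation of an enal gives the silyl dienol ether; its enol-ether geometry is lost again in step 4.

Step 4
Reactants: 3 (R)-2-methyl-3-(triethylsilyloxy)propanal; 5 tert-butyl{[(1E,3E)-2-ethylhexa-1,3-dien-1-yl]oxy}dimethylsilane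
Product: 6 (2E,4R,5S,6R)-2,4-diethyl-5-hydroxy-6-methyl-7-(triethylsilyloxy)hept-2-enal
Conditions: Me2AlCl (2.5 equiv), CH2Cl2, −78 °C; aq. NaHCO3
Reagents that add atoms: none
Why: Chelation-controlled vinylogous Mukaiyama aldol: Me2AlCl bridges the aldehyde and β-silyloxy oxygens so the diene attacks anti to the C-methyl group (5,6-anti), the open antiperiplanar transition state gives 4,5-syn as in Lewis-acid crotylations, and attack is at the γ-carbon because the α-carbon carries ethyl, which places the new ethyl stereocentre anti to the methyl one (the carbinol centre is oxidised later).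

Step 5
Reactants: 6 (2E,4R,5S,6R)-2,4-diethyl-5-hydroxy-6-methyl-7-(triethylsilyloxy)hept-2-enal
Product: 7 (2E,4R,5S,6R)-2,4-diethyl-6-methyl-5,7-bis(triethylsilyloxy)hept-2-enal
Conditions: TESOTf, 2,6-lutidine, CH2Cl2, −78 °C
Reagents that add atoms: triethylsilyl trifluoromethanesulfonate, CC[Si](CC)(CC)OS(=O)(=O)C(F)(F)F
Why: Silyl triflate silylation of the hindered secondary alcohol blocks retro-(vinylogous) aldol cleavage in the later basic steps.

Step 6
Reactants: 7 (2E,4R,5S,6R)-2,4-diethyl-6-methyl-5,7-bis(triethylsilyloxy)hept-2-enal; 8 2-(triphenylphosphoranylidene)butanal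
Product: 9 (2E,4E,6R,7S,8R)-2,4,6-triethyl-8-methyl-7,9-bis(triethylsilyloxy)nona-2,4-dienal
Conditions: toluene, 100 °C
Reagents that add atoms: none
Why: Wittig olefination with a formyl-stabilised ylide gives the (E)-trisubstituted enal, and the less electrophilic dienal product does not react further.

Step 7
Reactants: 9 (2E,4E,6R,7S,8R)-2,4,6-triethyl-8-methyl-7,9-bis(triethylsilyloxy)nona-2,4-dienal; 10 diethyl benzylphosphonate
Product: 11 (2R,3S,4R,5E,7E,9E)-4,6,8-triethyl-2-methyl-10-phenyl-1,3-bis(triethylsilyloxy)deca-5,7,9-triene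
Conditions: NaN(SiMe3)2, THF, −78 °C to rt
Reagents that add atoms: none
Why: Horner–Wadsworth–Emmons olefination with a benzylphosphonate anion gives the (E)-styrene, and addition to the non-enolisable aldehyde outruns deprotonation at the remote allylic stereocentre.

Step 8
Reactants: 11 (2R,3S,4R,5E,7E,9E)-4,6,8-triethyl-2-methyl-10-phenyl-1,3-bis(triethylsilyloxy)deca-5,7,9-triene
Product: 12 (2S,3S,4R,5E,7E,9E)-4,6,8-triethyl-2-methyl-10-phenyl-3-(triethylsilyloxy)deca-5,7,9-trienal
Conditions: (COCl)2, DMSO, CH2Cl2, −78 to −30 °C; Et3N, −78 °C to rt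
Reagents that add atoms: none
Why: Swern oxidation acts directly on the primary triethylsilyl ether (the chlorosulfonium reagent cleaves and oxidises it, while the hindered secondary silyl ether survives), and the α-stereocentre is kept at low temperature.

Step 9
Reactants: 12 (2S,3S,4R,5E,7E,9E)-4,6,8-triethyl-2-methyl-10-phenyl-3-(triethylsilyloxy)deca-5,7,9-trienal; 13 ethyl 2-(triphenylphosphoranylidene)butanoate
Product: 14 ethyl (2E,4R,5R,6R,7E,9E,11E)-2,6,8,10-tetraethyl-4-methyl-12-phenyl-5-(triethylsilyloxy)dodeca-2,7,9,11-tetraenoate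
Conditions: CH2Cl2, rt, 48 h
Reagents that add atoms: none
Why: Wittig olefination with an ester-stabilised ylide gives the (E)-2-ethyl enoate without epimerising the α-branched aldehyde.

Step 10
Reactants: 14 ethyl (2E,4R,5R,6R,7E,9E,11E)-2,6,8,10-tetraethyl-4-methyl-12-phenyl-5-(triethylsilyloxy)dodeca-2,7,9,11-tetraenoate
Product: 15 (2E,4R,5R,6R,7E,9E,11E)-2,6,8,10-tetraethyl-4-methyl-12-phenyl-5-(triethylsilyloxy)dodeca-2,7,9,11-tetraen-1-ol
Conditions: iBu2AlH (2.5 equiv), CH2Cl2, −78 °C; aq. KNaC4H4O6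
Reagents that add atoms: none
Why: DIBAL 1,2-reduction of the enoate gives the allylic alcohol, which turns the electron-poor alkene into a nucleophilic one that no longer cyclises thermally at rt.

Step 11
Reactants: 15 (2E,4R,5R,6R,7E,9E,11E)-2,6,8,10-tetraethyl-4-methyl-12-phenyl-5-(triethylsilyloxy)dodeca-2,7,9,11-tetraen-1-ol
Product: 16 (2E,4R,5R,6R,7E,9E,11E)-2,6,8,10-tetraethyl-4-methyl-12-phenyl-1,5-bis(triethylsilyloxy)dodeca-2,7,9,11-tetraene
Conditions: TESCl, imidazole, CH2Cl2, 0 °C
Reagents that add atoms: chlorotriethylsilane, CC[Si](Cl)(CC)CC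
Why: Silylation masks the hydroxyl group, which would otherwise add to the styrene radical cation formed in step 12.

Step 12
Reactants: 16 (2E,4R,5R,6R,7E,9E,11E)-2,6,8,10-tetraethyl-4-methyl-12-phenyl-1,5-bis(triethylsilyloxy)dodeca-2,7,9,11-tetraene
Product: 17 (1R,2R,3R,3aS,4S,5R,7aS)-1,4,5,7-tetraethyl-3-methyl-5-[(E)-2-phenylethenyl]-2-(triethylsilyloxy)-4-[(triethylsilyloxy)methyl]-2,3,3a,4,5,7a-hexahydro-1H-indene
Conditions: undivided cell, carbon-felt anode, Pt cathode, +1.1 V vs Ag/AgCl, 0.3 F/mol, 1.0 M LiClO4 in MeNO2, 2,6-di-tert-butylpyridine (10 mol %), 5 mM, rt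
Reagents that add atoms: none
Why: Proposed new method: anodic hole-catalysed intramolecular Diels–Alder in which the diene is the ionised partner — the phenyltriene is the only group oxidised at +1.1 V (estimated Eox about +1.1 V vs SCE; isolated alkenes and silyl ethers lie above +1.8 V), its radical cation is attacked 5-exo at the diene terminus by the nucleophilic trisubstituted alkene, and the resulting tertiary radical/phenylpentadienyl cation pair collapses at the ethyl- and styryl-bearing carbon faster than C–C rotation (radical-to-cation coupling tolerates the vicinal quaternary centres) to give the cyclohexene radical cation, which is reduced by another molecule of 16 (chain) or at the cathode, so only a catalytic charge is needed; ground-state hole catalysis avoids the triplet E/Z scrambling of the triene that sensitisation would cause, so alkene geometry is transcribed into the two quaternary centres, while the ring-fusion centres follow from the two allylic stereocentres, each holding its C–H in the alkene plane (A(1,3) strain against the cis ethyl group) and together allowing only the trans-fused, doubly matched transition state; closest known reaction type: anodically, aminium-salt or photoredox initiated radical-cation Diels–Alder reactions of electron-rich styrenes and enol ethers with dienes, where the dienophile and not the diene is oxidised.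

Step 13
Reactants: 17 (1R,2R,3R,3aS,4S,5R,7aS)-1,4,5,7-tetraethyl-3-methyl-5-[(E)-2-phenylethenyl]-2-(triethylsilyloxy)-4-[(triethylsilyloxy)methyl]-2,3,3a,4,5,7a-hexahydro-1H-indene
Product: 20 isospiculoic acid A, via diol 18 (not isolated), via keto aldehyde 19 (not isolated)
Conditions: CrO3, H2SO4, H2O, acetone, 0 °C to rt
Reagents that add atoms: water, O
Why: Jones oxidation: the aqueous acid cleaves both triethylsilyl ethers, the secondary alcohol goes to the ketone and the neopentyl primary alcohol through the aldehyde hydrate to the acid; no lactol can form because the ring oxygen and the C4 substituent are trans on the cyclopentane, and both α-centres already hold the thermodynamically preferred configuration (each substituent trans to the adjacent ring bond).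

## Compound list

1 | methyl (R)-3-hydroxy-2-methylpropanoate ((R)-Roche ester) | COC(=O)[C@@H](CO)C | starting material
2 | methyl (R)-2-methyl-3-(triethylsilyloxy)propanoate | COC(=O)[C@@H](CO[Si](CC)(CC)CC)C | intermediate
3 | (R)-2-methyl-3-(triethylsilyloxy)propanal | O=C[C@@H](CO[Si](CC)(CC)CC)C | intermediate
4 | (E)-2-ethylhex-2-enal | CCC/C=C(\CC)C=O | starting material
5 | tert-butyl{[(1E,3E)-2-ethylhexa-1,3-dien-1-yl]oxy}dimethylsilane | CC/C=C/C(CC)=C/O[Si](C)(C)C(C)(C)C | intermediate
6 | (2E,4R,5S,6R)-2,4-diethyl-5-hydroxy-6-methyl-7-(triethylsilyloxy)hept-2-enal | O=C/C(CC)=C/[C@@H](CC)[C@H](O)[C@H](C)CO[Si](CC)(CC)CC | intermediate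
7 | (2E,4R,5S,6R)-2,4-diethyl-6-methyl-5,7-bis(triethylsilyloxy)hept-2-enal | O=C/C(CC)=C/[C@@H](CC)[C@H](O[Si](CC)(CC)CC)[C@H](C)CO[Si](CC)(CC)CC | intermediate
8 | 2-(triphenylphosphoranylidene)butanal | CCC(C=O)=P(c1ccccc1)(c1ccccc1)c1ccccc1 | starting material
9 | (2E,4E,6R,7S,8R)-2,4,6-triethyl-8-methyl-7,9-bis(triethylsilyloxy)nona-2,4-dienal | O=C/C(CC)=C/C(CC)=C/[C@@H](CC)[C@H](O[Si](CC)(CC)CC)[C@H](C)CO[Si](CC)(CC)CC | intermediate
10 | diethyl benzylphosphonate | CCOP(=O)(Cc1ccccc1)OCC | starting material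
11 | (2R,3S,4R,5E,7E,9E)-4,6,8-triethyl-2-methyl-10-phenyl-1,3-bis(triethylsilyloxy)deca-5,7,9-triene | CC[Si](CC)(CC)OC[C@@H](C)[C@@H](O[Si](CC)(CC)CC)[C@H](CC)/C=C(CC)/C=C(CC)/C=C/c1ccccc1 | intermediate
12 | (2S,3S,4R,5E,7E,9E)-4,6,8-triethyl-2-methyl-10-phenyl-3-(triethylsilyloxy)deca-5,7,9-trienal | O=C[C@@H](C)[C@@H](O[Si](CC)(CC)CC)[C@H](CC)/C=C(CC)/C=C(CC)/C=C/c1ccccc1 | intermediate
13 | ethyl 2-(triphenylphosphoranylidene)butanoate | CCOC(=O)C(CC)=P(c1ccccc1)(c1ccccc1)c1ccccc1 | starting material
14 | ethyl (2E,4R,5R,6R,7E,9E,11E)-2,6,8,10-tetraethyl-4-methyl-12-phenyl-5-(triethylsilyloxy)dodeca-2,7,9,11-tetraenoate | CCOC(=O)/C(CC)=C/[C@@H](C)[C@@H](O[Si](CC)(CC)CC)[C@H](CC)/C=C(CC)/C=C(CC)/C=C/c1ccccc1 | intermediate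
15 | (2E,4R,5R,6R,7E,9E,11E)-2,6,8,10-tetraethyl-4-methyl-12-phenyl-5-(triethylsilyloxy)dodeca-2,7,9,11-tetraen-1-ol | OC/C(CC)=C/[C@@H](C)[C@@H](O[Si](CC)(CC)CC)[C@H](CC)/C=C(CC)/C=C(CC)/C=C/c1ccccc1 | intermediate
16 | (2E,4R,5R,6R,7E,9E,11E)-2,6,8,10-tetraethyl-4-methyl-12-phenyl-1,5-bis(triethylsilyloxy)dodeca-2,7,9,11-tetraene | CC[Si](CC)(CC)OC/C(CC)=C/[C@@H](C)[C@@H](O[Si](CC)(CC)CC)[C@H](CC)/C=C(CC)/C=C(CC)/C=C/c1ccccc1 | intermediate
17 | (1R,2R,3R,3aS,4S,5R,7aS)-1,4,5,7-tetraethyl-3-methyl-5-[(E)-2-phenylethenyl]-2-(triethylsilyloxy)-4-[(triethylsilyloxy)methyl]-2,3,3a,4,5,7a-hexahydro-1H-indene | CCC1=C[C@](/C=C/c2ccccc2)(CC)[C@@](CC)(CO[Si](CC)(CC)CC)[C@H]2[C@H]1[C@@H](CC)[C@H](O[Si](CC)(CC)CC)[C@@H]2C | intermediate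
18 | (1R,2R,3R,3aS,4S,5R,7aS)-1,4,5,7-tetraethyl-4-(hydroxymethyl)-3-methyl-5-[(E)-2-phenylethenyl]-2,3,3a,4,5,7a-hexahydro-1H-inden-2-ol (diol) | CCC1=C[C@](/C=C/c2ccccc2)(CC)[C@@](CC)(CO)[C@H]2[C@H]1[C@@H](CC)[C@H](O)[C@@H]2C | intermediate (not isolated)
19 | (1R,3R,3aS,4S,5R,7aS)-1,4,5,7-tetraethyl-3-methyl-2-oxo-5-[(E)-2-phenylethenyl]-2,3,3a,4,5,7a-hexahydro-1H-indene-4-carbaldehyde (keto aldehyde) | CCC1=C[C@](/C=C/c2ccccc2)(CC)[C@@](CC)(C=O)[C@H]2[C@H]1[C@@H](CC)C(=O)[C@@H]2C | intermediate (not isolated)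
20 | isospiculoic acid A, (1R,3R,3aS,4S,5R,7aS)-1,4,5,7-tetraethyl-3-methyl-2-oxo-5-[(E)-2-phenylethenyl]-2,3,3a,4,5,7a-hexahydro-1H-indene-4-carboxylic acid | CCC1=C[C@](/C=C/c2ccccc2)(CC)[C@@](CC)(C(=O)O)[C@H]2[C@H]1[C@@H](CC)C(=O)[C@@H]2C | target

## Step count and risks

Total: 13 steps. Longest linear sequence: 12 steps (1, 2, 4 to 13 from the Roche ester); step 3 is a one-step side branch.

The three steps most likely to fail:

Step 12 (the proposed new electrochemical cycloaddition). The diene-centred radical cation may close too slowly, lose alkene geometry or give vinylcyclobutanes. The fallback uses known chemistry and sets out from enoate 14. Heating 14 in toluene (BHT, 110 °C) brings about the thermal intramolecular Diels–Alder reaction of the activated enoate, the established ring-forming mode for this polyketide family, under the same double allylic-strain control. It gives ethyl (1R,2R,3R,3aS,4S,5R,7aS)-1,4,5,7-tetraethyl-3-methyl-5-[(E)-2-phenylethenyl]-2-(triethylsilyloxy)-2,3,3a,4,5,7a-hexahydro-1H-indene-4-carboxylate F2. LiAlH4 (Et2O, 0 °C to rt) then reduces the hindered ester to [(1R,2R,3R,3aS,4S,5R,7aS)-1,4,5,7-tetraethyl-3-methyl-5-[(E)-2-phenylethenyl]-2-(triethylsilyloxy)-2,3,3a,4,5,7a-hexahydro-1H-inden-4-yl]methanol F3. F3 is taken through the conditions of step 13 in place of 17 and comes back to the route at 20.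

Step 4 (open-transition-state aldol; two stereocentres must both come out right). If the syn/chelate selectivity is poor, the fallback sets out from 3 and replaces the open transition state by a closed one. Allylboration of 3 with (Z)-pent-2-enylboronic acid pinacol ester (toluene, −78 °C to rt, aqueous work-up) goes through a chair transition state (Z gives syn, and Z-reagents add anti-Felkin to α-methyl aldehydes). It gives (2R,3S,4R)-4-ethyl-2-methyl-1-(triethylsilyloxy)hex-5-en-3-ol F1. Cross-metathesis of F1 with 2-ethylacrolein (second-generation Hoveyda–Grubbs catalyst, C31H38Cl2N2ORu, CH2Cl2, 40 °C) gives the (E)-enal and comes back to the route at 6.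

Step 13 (one-pot desilylation and double oxidation in aqueous acid). The γ,δ-unsaturated acid and the neopentyl aldehyde stage may not tolerate the Jones medium. The fallback sets out from 17 and separates the events under near-neutral conditions: HF·pyridine (THF, 0 °C) gives diol 18, now isolated; Dess–Martin periodinane with NaHCO3 (CH2Cl2) gives keto aldehyde 19, now isolated; Pinnick oxidation (NaClO2, NaH2PO4, 2-methylbut-2-ene, tBuOH/H2O) comes back to the route at 20. New compounds on its way: none F0.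

## Further compounds

F1 | step 4 | (2R,3S,4R)-4-ethyl-2-methyl-1-(triethylsilyloxy)hex-5-en-3-ol | C=C[C@@H](CC)[C@H](O)[C@H](C)CO[Si](CC)(CC)CC
F2 | step 12 | ethyl (1R,2R,3R,3aS,4S,5R,7aS)-1,4,5,7-tetraethyl-3-methyl-5-[(E)-2-phenylethenyl]-2-(triethylsilyloxy)-2,3,3a,4,5,7a-hexahydro-1H-indene-4-carboxylate | CCC1=C[C@](/C=C/c2ccccc2)(CC)[C@@](CC)(C(=O)OCC)[C@H]2[C@H]1[C@@H](CC)[C@H](O[Si](CC)(CC)CC)[C@@H]2C
F3 | step 12 | [(1R,2R,3R,3aS,4S,5R,7aS)-1,4,5,7-tetraethyl-3-methyl-5-[(E)-2-phenylethenyl]-2-(triethylsilyloxy)-2,3,3a,4,5,7a-hexahydro-1H-inden-4-yl]methanol | CCC1=C[C@](/C=C/c2ccccc2)(CC)[C@@](CC)(CO)[C@H]2[C@H]1[C@@H](CC)[C@H](O[Si](CC)(CC)CC)[C@@H]2C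
F0 | step 13 | none | none
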